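Ring B of the tetrahydroisoquinoline (isoquinoline numbering) is cut at C4–C4a and C1–C8a, so that all its carbons and the nitrogen arrive in one palladium/norbornene (Catellani) relay on 1-iodo-2,4-dimethoxybenzene: ortho C–H alkylation by (S)-2-methyl-1-tosylaziridine, then ipso Suzuki coupling with a 1-ethoxyvinyl boronate. The step exploits the adjacent carbons C4a and C8a of ring A: C8a (the iodide carbon) is blocked on its other side by the C8 methoxy group, C4a is the only free ortho C–H, and the C3 methyl/nitrogen unit is a ring-opened (S)-aziridine. Cyclisation, trans reduction, C5 bromination and a Negishi coupling with the naphthyl fragment complete the target.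

Key step: step 2

Assumption: the biaryl axis carries no descriptor in the target, so the coupling is planned without axial control; both rotamers about C5–C1' have the drawn (1S,3S) structure and can be separated by chromatography if a single one is wanted.

Step 1
Reactants: 1 (S)-alaninol
Product: 4 (S)-2-methyl-1-tosylaziridine, via N-tosyl alaninol 2 (not isolated), via bis-tosylate 3 (not isolated)
Conditions: TsCl (2.2 equiv), KOH, CH2Cl2/H2O, 0 °C to rt
Reagents that add atoms: p-toluenesulfonyl chloride, Cc1ccc(cc1)S(Cl)(=O)=O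
Why: N- then O-sulfonylation is followed by base-induced 3-exo-tet displacement of the primary tosylate by the sulfonamide anion (Wenker-type aziridine closure), which never touches the stereocenter, so it stays S.

Step 2
Reactants: 5 1-iodo-2,4-dimethoxybenzene; 4 (S)-2-methyl-1-tosylaziridine; 6 2-(1-ethoxyvinyl)-4,4,5,5-tetramethyl-1,3,2-dioxaborolane
Product: 7 N-[(2S)-1-[2-(1-ethoxyvinyl)-3,5-dimethoxyphenyl]propan-2-yl]-4-methylbenzenesulfonamide
Conditions: Pd(OAc)2 (10 mol%), P(2-furyl)3 (22 mol%), norbornene (2 equiv), Cs2CO3, MeCN/H2O (20:1), 80 °C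
Reagents that add atoms: none
Why: Catellani reaction: zerovalent palladium adds to the C–I bond of 5, norbornene inserts, and the only free ortho C–H (C6 of 5, the future C4a) is palladated to a divalent aryl–norbornyl palladacycle, which opens aziridine 4 at its CH2 carbon in an SN2-type oxidative addition to tetravalent palladium before reductive elimination forms C4–C4a. With both ortho positions filled, norbornene is extruded by β-carbon elimination and the aryl palladium at the future C8a undergoes Suzuki–Miyaura transmetalation with 6 and reductive elimination, forming C1–C8a. The closest known reaction type is the palladium/norbornene ortho-alkylation of aryl iodides by N-sulfonyl aziridines combined with ipso Suzuki termination. No ring is closed and no stereocenter is formed: the S centre of 4 passes through untouched because the palladacycle attacks the unsubstituted ring carbon. Mono-alkylation at a single site is secured by the C2 methoxy group of 5, which blocks the second ortho position and drives norbornene extrusion, and regioselective aziridine opening is secured by the methyl group shielding the other ring carbon. Termination by the boronate must outrun C–N bond formation by the sulfonamide at the ipso carbon and direct coupling of 5, which excess norbornene, excess boronate and water in the base system are meant to ensure.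

Step 3
Reactants: 7 N-[(2S)-1-[2-(1-ethoxyvinyl)-3,5-dimethoxyphenyl]propan-2-yl]-4-methylbenzenesulfonamide
Product: 10 (3S)-6,8-dimethoxy-1,3-dimethyl-3,4-dihydroisoquinoline, via amine 8 (not isolated), via amino ketone 9 (not isolated)
Conditions: Na, naphthalene, DME, −78 °C; then 2 M HCl, rt; then NaOH (pH 11)
Reagents that add atoms: none
Why: Single-electron reductive cleavage of the S–N bond (sodium naphthalenide detosylation) should spare the twisted, electron-rich aryl enol ether, aqueous acid then hydrolyses the enol ether to the methyl ketone, and on basification the amino ketone condenses to the six-membered cyclic imine with C3 untouched.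

Step 4
Reactants: 10 (3S)-6,8-dimethoxy-1,3-dimethyl-3,4-dihydroisoquinoline
Product: 11 (1S,3S)-6,8-dimethoxy-1,3-dimethyl-1,2,3,4-tetrahydroisoquinoline
Conditions: AlMe3, then LiAlH4, THF, −78 to 0 °C; H2O quench
Reagents that add atoms: none
Why: Hydride reduction of the imine after AlMe3 complexation of nitrogen: the bulky N–Al unit pushes the C3 methyl pseudo-axial, and axial hydride delivery at C1 through a chair-like transition state places the C1 methyl trans to it, so the 3S centre should set 1S (substrate control).

Step 5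
Reactants: 11 (1S,3S)-6,8-dimethoxy-1,3-dimethyl-1,2,3,4-tetrahydroisoquinoline
Product: 12 (1S,3S)-2-benzyl-6,8-dimethoxy-1,3-dimethyl-1,2,3,4-tetrahydroisoquinoline
Conditions: BnBr, K2CO3, MeCN, 60 °C
Reagents that add atoms: benzyl bromide, BrCc1ccccc1
Why: SN2 N-alkylation of the secondary amine masks N–H for the halogenation and organometallic steps with a group that hydrogenolysis removes.

Step 6
Reactants: 12 (1S,3S)-2-benzyl-6,8-dimethoxy-1,3-dimethyl-1,2,3,4-tetrahydroisoquinoline
Product: 13 (1S,3S)-2-benzyl-5-bromo-6,8-dimethoxy-1,3-dimethyl-1,2,3,4-tetrahydroisoquinoline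
Conditions: Br2 (1.0 equiv), AcOH, rt
Reagents that add atoms: bromine, BrBr
Why: Electrophilic aromatic bromination of the protonated amine should occur at C5, which is para to the C8 methoxy and ortho to the C6 methoxy and less crowded than C7 between the two methoxy groups.

Step 7
Reactants: 14 N,N-diethyl-2-methoxybenzamide; 15 3-bromo-2-methylprop-1-ene
Product: 18 N,N-diethyl-2-methoxy-6-(2-methylprop-2-en-1-yl)benzamide, via aryllithium 16 (not isolated), via arylmagnesium bromide 17 (not isolated)
Conditions: s-BuLi, TMEDA, THF, −78 °C; MgBr2·OEt2; then 15, −78 °C to rt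
Reagents that add atoms: none
Why: Directed ortho-metalation by the tertiary amide (a stronger director than methoxy, so C6 is lithiated), transmetalation to the aryl Grignard reagent and allylation with the symmetrical allylic bromide.

Step 8
Reactants: 18 N,N-diethyl-2-methoxy-6-(2-methylprop-2-en-1-yl)benzamide
Product: 20 8-methoxy-3-methylnaphthalen-1-ol, via naphthalenone 19 (not isolated)
Conditions: LiN(iPr)2 (2.2 equiv), THF, −78 °C to rt; then aq HCl
Reagents that add atoms: none
Why: Anionic annulation of an ortho-allyl benzamide (intramolecular Claisen-type acylation): the doubly activated benzylic/allylic proton is removed, the terminal carbon of the allyl anion attacks the amide carbonyl to close a six-membered ring, diethylamide is lost and the dienone tautomerises to the naphthol.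

Step 9
Reactants: 20 8-methoxy-3-methylnaphthalen-1-ol
Product: 21 1,8-dimethoxy-3-methylnaphthalene
Conditions: MeI, K2CO3, DMF, rt
Reagents that add atoms: iodomethane, CI
Why: Williamson ether synthesis on the naphtholate.

Step 10
Reactants: 21 1,8-dimethoxy-3-methylnaphthalene
Product: 22 1-bromo-4,5-dimethoxy-2-methylnaphthalene
Conditions: NBS, MeCN, 0 °C to rt
Reagents that add atoms: N-bromosuccinimide, BrN1C(=O)CCC1=O
Why: Electrophilic aromatic bromination should go para to the methoxy group of the methyl-bearing ring, whose α position is additionally activated by the ortho methyl group, in preference to the corresponding position of the other ring.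

Step 11
Reactants: 22 1-bromo-4,5-dimethoxy-2-methylnaphthalene; 13 (1S,3S)-2-benzyl-5-bromo-6,8-dimethoxy-1,3-dimethyl-1,2,3,4-tetrahydroisoquinoline
Product: 25 (1S,3S)-2-benzyl-5-(4,5-dimethoxy-2-methylnaphthalen-1-yl)-6,8-dimethoxy-1,3-dimethyl-1,2,3,4-tetrahydroisoquinoline, via naphthyllithium 23 (not isolated), via naphthylzinc chloride 24 (not isolated)
Conditions: 22, t-BuLi (2 equiv), THF, −78 °C; ZnCl2, −78 °C to rt; then 13, Pd(OAc)2 (4 mol%), RuPhos (8 mol%), THF/NMP, 70 °C
Reagents that add atoms: none
Why: Negishi coupling: halogen–lithium exchange and transmetalation give an arylzinc that does not suffer protodemetalation under the anhydrous conditions, and a bulky dialkylbiarylphosphine on palladium is the established way to forge tetra-ortho-substituted biaryl bonds.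

Step 12
Reactants: 25 (1S,3S)-2-benzyl-5-(4,5-dimethoxy-2-methylnaphthalen-1-yl)-6,8-dimethoxy-1,3-dimethyl-1,2,3,4-tetrahydroisoquinoline
Product: 26 (1S,3S)-5-(4,5-dimethoxy-2-methylnaphthalen-1-yl)-6,8-dimethoxy-1,3-dimethyl-1,2,3,4-tetrahydroisoquinoline (CNP0168593.3)
Conditions: H2 (1 atm), 10% Pd/C, MeOH, rt
Reagents that add atoms: none
Why: Hydrogenolysis of the N-benzyl C–N bond, which leaves the aryl ethers, the naphthalene and both stereocenters untouched.

Compound list
1 | (S)-alaninol, (2S)-2-aminopropan-1-ol | C[C@H](N)CO | starting material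
2 | N-[(2S)-1-hydroxypropan-2-yl]-4-methylbenzenesulfonamide | C[C@@H](CO)NS(=O)(=O)c1ccc(C)cc1 | intermediate
3 | (2S)-2-[(4-methylphenyl)sulfonylamino]propyl 4-methylbenzenesulfonate | C[C@@H](COS(=O)(=O)c1ccc(C)cc1)NS(=O)(=O)c1ccc(C)cc1 | intermediate
4 | (S)-2-methyl-1-tosylaziridine | C[C@H]1CN1S(=O)(=O)c1ccc(C)cc1 | intermediate
5 | 1-iodo-2,4-dimethoxybenzene | COc1ccc(I)c(OC)c1 | starting material
6 | 2-(1-ethoxyvinyl)-4,4,5,5-tetramethyl-1,3,2-dioxaborolane | CCOC(=C)B1OC(C)(C)C(C)(C)O1 | starting material
7 | N-[(2S)-1-[2-(1-ethoxyvinyl)-3,5-dimethoxyphenyl]propan-2-yl]-4-methylbenzenesulfonamide | CCOC(=C)c1c(OC)cc(OC)cc1C[C@H](C)NS(=O)(=O)c1ccc(C)cc1 | intermediate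
8 | (2S)-1-[2-(1-ethoxyvinyl)-3,5-dimethoxyphenyl]propan-2-amine | CCOC(=C)c1c(OC)cc(OC)cc1C[C@H](C)N | intermediate
9 | 1-{2-[(2S)-2-aminopropyl]-4,6-dimethoxyphenyl}ethan-1-one | CC(=O)c1c(OC)cc(OC)cc1C[C@H](C)N | intermediate
10 | (3S)-6,8-dimethoxy-1,3-dimethyl-3,4-dihydroisoquinoline | COc1cc(OC)c2c(c1)C[C@H](C)N=C2C | intermediate
11 | (1S,3S)-6,8-dimethoxy-1,3-dimethyl-1,2,3,4-tetrahydroisoquinoline | COc1cc(OC)c2c(c1)C[C@H](C)N[C@H]2C | intermediate
12 | (1S,3S)-2-benzyl-6,8-dimethoxy-1,3-dimethyl-1,2,3,4-tetrahydroisoquinoline | COc1cc(OC)c2c(c1)C[C@H](C)N(Cc1ccccc1)[C@H]2C | intermediate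
13 | (1S,3S)-2-benzyl-5-bromo-6,8-dimethoxy-1,3-dimethyl-1,2,3,4-tetrahydroisoquinoline | COc1cc(OC)c2c(c1Br)C[C@H](C)N(Cc1ccccc1)[C@H]2C | intermediate
14 | N,N-diethyl-2-methoxybenzamide | CCN(CC)C(=O)c1ccccc1OC | starting material
15 | 3-bromo-2-methylprop-1-ene | CC(=C)CBr | starting material
16 | [2-(diethylcarbamoyl)-3-methoxyphenyl]lithium | [Li]c1cccc(OC)c1C(=O)N(CC)CC | intermediate
17 | [2-(diethylcarbamoyl)-3-methoxyphenyl]magnesium bromide | Br[Mg]c1cccc(OC)c1C(=O)N(CC)CC | intermediate
18 | N,N-diethyl-2-methoxy-6-(2-methylprop-2-en-1-yl)benzamide | CCN(CC)C(=O)c1c(CC(C)=C)cccc1OC | intermediate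
19 | 8-methoxy-3-methylnaphthalen-1(2H)-one | COc1cccc2C=C(C)CC(=O)c12 | intermediate
20 | 8-methoxy-3-methylnaphthalen-1-ol | COc1cccc2cc(C)cc(O)c12 | intermediate
21 | 1,8-dimethoxy-3-methylnaphthalene | COc1cccc2cc(C)cc(OC)c12 | intermediate
22 | 1-bromo-4,5-dimethoxy-2-methylnaphthalene | COc1cccc2c(Br)c(C)cc(OC)c12 | intermediate
23 | (4,5-dimethoxy-2-methylnaphthalen-1-yl)lithium | [Li]c1c(C)cc(OC)c2c(OC)cccc12 | intermediate
24 | (4,5-dimethoxy-2-methylnaphthalen-1-yl)zinc chloride | Cl[Zn]c1c(C)cc(OC)c2c(OC)cccc12 | intermediate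
25 | (1S,3S)-2-benzyl-5-(4,5-dimethoxy-2-methylnaphthalen-1-yl)-6,8-dimethoxy-1,3-dimethyl-1,2,3,4-tetrahydroisoquinoline | COc1cc(OC)c2c(c1-c1c(C)cc(OC)c3c(OC)cccc13)C[C@H](C)N(Cc1ccccc1)[C@H]2C | intermediate
26 | (1S,3S)-5-(4,5-dimethoxy-2-methylnaphthalen-1-yl)-6,8-dimethoxy-1,3-dimethyl-1,2,3,4-tetrahydroisoquinoline (CNP0168593.3) | COc1cc(OC)c2c(c1-c1c(C)cc(OC)c3c(OC)cccc13)C[C@H](C)N[C@H]2C | target

Total step count: 12 steps.
Longest linear sequence: 8 steps (steps 1–6, 11 and 12, from 1 to 26); the naphthalene branch (steps 7–10) joins at step 11.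

Steps most likely to fail

Step 2 (key step). The relay may be cut short by direct Suzuki coupling of 5 before norbornene insertion. After the alkylation, the sulfonamide nitrogen may close onto the ipso carbon by C–N bond formation instead of the boronate coupling there. The aziridine may also be consumed by base or iodide. Fallback on known chemistry: setting out from aziridine 4, copper-catalysed ring opening at the CH2 carbon with commercial 3,5-dimethoxyphenylmagnesium bromide (CuI cat., THF, −30 °C) should give N-[(2S)-1-(3,5-dimethoxyphenyl)propan-2-yl]-4-methylbenzenesulfonamide F1. Detosylation (Na, naphthalene, DME, −78 °C) would give (2S)-1-(3,5-dimethoxyphenyl)propan-2-amine F2, and acetylation (Ac2O, Et3N, CH2Cl2) N-[(2S)-1-(3,5-dimethoxyphenyl)propan-2-yl]acetamide F3. Bischler–Napieralski cyclisation (POCl3, MeCN, reflux) at either of the two equivalent positions ortho to the side chain comes back to the route at 10.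

Step 11. Transmetalation and reductive elimination at the tetra-ortho-substituted axis may be slow, so that protonolysis or homocoupling of the naphthylzinc reagent and reduction of the bromide take over. Fallback with the roles of the partners reversed: setting out from 13, Miyaura borylation (B2pin2, Pd(OAc)2, SPhos, KOAc, dioxane, 100 °C) would give (1S,3S)-2-benzyl-6,8-dimethoxy-1,3-dimethyl-5-(4,4,5,5-tetramethyl-1,3,2-dioxaborolan-2-yl)-1,2,3,4-tetrahydroisoquinoline F6. Suzuki–Miyaura coupling of F6 with bromide 22 (Pd(OAc)2, SPhos, K3PO4, toluene/H2O, 100 °C) comes back at 25.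

Step 3. S–N cleavage may stall because the sulfonamide is deprotonated by the reductant, or the enol ether may be hydrolysed early so that the ketone is then reduced. Fallback by activation and mild cleavage: setting out from 7, N-acylation (Boc2O, DMAP, MeCN) should give tert-butyl N-[(2S)-1-[2-(1-ethoxyvinyl)-3,5-dimethoxyphenyl]propan-2-yl]-N-(4-methylphenyl)sulfonylcarbamate F4. Its weakened S–N bond is cleaved with Mg in MeOH under sonication to tert-butyl N-[(2S)-1-[2-(1-ethoxyvinyl)-3,5-dimethoxyphenyl]propan-2-yl]carbamate F5. Aqueous HCl then removes the carbamate and hydrolyses the enol ether, and basification closes the imine, coming back at 10.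

Further compounds
F1 | step 2 | N-[(2S)-1-(3,5-dimethoxyphenyl)propan-2-yl]-4-methylbenzenesulfonamide | COc1cc(OC)cc(C[C@H](C)NS(=O)(=O)c2ccc(C)cc2)c1
F2 | step 2 | (2S)-1-(3,5-dimethoxyphenyl)propan-2-amine | COc1cc(OC)cc(C[C@H](C)N)c1
F3 | step 2 | N-[(2S)-1-(3,5-dimethoxyphenyl)propan-2-yl]acetamide | COc1cc(OC)cc(C[C@H](C)NC(C)=O)c1
F4 | step 3 | tert-butyl N-[(2S)-1-[2-(1-ethoxyvinyl)-3,5-dimethoxyphenyl]propan-2-yl]-N-(4-methylphenyl)sulfonylcarbamate | CCOC(=C)c1c(OC)cc(OC)cc1C[C@H](C)N(C(=O)OC(C)(C)C)S(=O)(=O)c1ccc(C)cc1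
F5 | step 3 | tert-butyl N-[(2S)-1-[2-(1-ethoxyvinyl)-3,5-dimethoxyphenyl]propan-2-yl]carbamate | CCOC(=C)c1c(OC)cc(OC)cc1C[C@H](C)NC(=O)OC(C)(C)C
F6 | step 11 | (1S,3S)-2-benzyl-6,8-dimethoxy-1,3-dimethyl-5-(4,4,5,5-tetramethyl-1,3,2-dioxaborolan-2-yl)-1,2,3,4-tetrahydroisoquinoline | COc1cc(OC)c2c(c1B1OC(C)(C)C(C)(C)O1)C[C@H](C)N(Cc1ccccc1)[C@H]2C
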